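All runs are calculated from invented constants; noise was put on by code.

| flask | starting material | reagent | time |
|---|---|---|---|
| ash | 250 mM | 375 mM |  |
| alder | 150 mM | 275 mM |  |
| oak | 380 mM | 375 mM |  |
| cedar | 250 mM | 375 mM | 140 min |

| run | time / min | [target] / mM |
|---|---|---|
| ash run | 2.0 | 11.6 |
| ash run | 6.2 | 31.6 |
| ash run | 12 | 49.0 |
| ash run | 19 | 64.2 |
| ash run | 27 | 83.7 |
| ash run | 36 | 94.5 |
| ash run | 46 | 101.8 |
| ash run | 57 | 109.7 |
| alder run | 2.0 | 3.7 |
| alder run | 6.2 | 9.3 |
| alder run | 12 | 20.4 |
| alder run | 19 | 28.0 |
| alder run | 27 | 32.9 |
| alder run | 36 | 40.8 |
| alder run | 46 | 46.3 |
| alder run | 57 | 48.0 |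
| oak run | 2.0 | 16.2 |
| oak run | 6.2 | 44.4 |
| oak run | 12 | 71.6 |
| oak run | 19 | 98.9 |
| oak run | 27 | 110.0 |
| oak run | 36 | 120.2 |
| oak run | 46 | 137.3 |
| oak run | 57 | 137.5 |

(standard deviation of a reading: 2 mM)

1. how the opening rate goes with [starting material] round the charge of the ash run: the exponent of the rate at two percent of starting material gone to target (one fixed amount of target, the same in the runs compared)
2. how the opening rate goes with [reagent] round the charge of the ash run: the exponent of the rate at two percent of starting material gone to target
3. target in the cedar run at 140 min, as a share of the starting material charged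

- Overall: starting material + reagent -> target.
- Constant volume, constant temperature.
- "The second partner" is reagent.
- An order is taken over about fifteen percent of the charge, up and down.

1. The closed vessel of the ash run seems to be coming to rest, so I turn the question round: for a true stop, formation at the last ash reading would have to have faded to the slope still seen there, and I test this.

2. Mean rates over the first 6.2 min give an exponent of 0.812 in starting material from oak against ash; alder against ash, with starting material taken as first order, then gives 2.30 in reagent, so within the scatter I commit to 1 and 2.

3. With those orders, and counting consumed material as the target in hand, the last ash reading keeps a share of 0.281 of the opening rate of 5.80 mM min⁻¹, which is 1.63 mM min⁻¹, while ash still climbs at 0.718 mM min⁻¹, so formation reckoned this way runs faster than the climb.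

4. I call the gap per unit of target the drain constant, a first-order loss constant, and read it in ash as 0.008304 min⁻¹, so target halves in 83.5 min; oak, reckoned alike, reads 0.0149 min⁻¹, with wide scatter.

5. For cedar I decay the last ash reading over the remaining 83.0 min and add new formation at half its last value, decayed over the middle of that stretch, which gives 41.2 %.

6. The forecast says 0.9, 1.7 and 49 %, holding that the levelling “looks like an equilibrium or a stall”; my cedar figure is lower than its figure.

The flask gives 1.0, 2.0 and 38.7 %.

    starting material + 2 reagent → target + reagent (0.1656 M⁻² min⁻¹)
    target → decomposed product (0.006960 min⁻¹)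

Cedar ends at 96.7 mM, lower than the 109.7 mM read in ash at 57 min from the same charge, so target falls somewhere after that reading. The reason is the loss of target to decomposed product, the step that my drain constant, read as 0.00830 min⁻¹ from ash, was an estimate of: with the step's own constant of 0.00696 min⁻¹, the cedar target at 140 min is losing 0.673 mM min⁻¹. Without that loss the simulated cedar run holds 75.1 % against 38.7 %, a gap of 36 percentage points.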